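**Plan**
1. Retrosynthesis: the C7 methyl is cut first (MeLi on a ring A ketone). In ring B, O1–C2(Me2)–C3–C4 together with C9a are read as a 2,2-dimethylfuran-3(2H)-one whose C4=C9a double bond has taken up C5 and C5a, the CH2= and C(Me)= of an isopropenyl group four atoms away (C9, C8, C7, C6). A temporary C4–C9a cyclobutane bond is reinstated, and C4–C5 and C5a–C9a are cut together ([2+2]).
2. The open-chain precursor is cut at C8–C9 (furanone dienolate + epoxide) and at C6–Cβ (auxiliary-controlled alkylation with the allylic bromide of the hydroazulene). The hydroazulene is cut at C7′–C8′ (ring-closing metathesis), C5′–C6′ (crotylboration), C8a′–vinyl (epoxide opening) and C3a′–C4′ (Ireland–Claisen).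
3. Forward: ring D from (S)-linalool by metathesis, then the C4′ quaternary centre, epoxide/vinyl cuprate, ring C by crotylboration and metathesis, and the exocyclic allylic bromide. Union by alkylation of a senecioyl oxazolidinone, then the furanone tether. Photocycloaddition closes ring A and a cyclobutane; reductive fragmentation turns furanone plus cyclobutane into ring B; reduction at C3 and methyl addition at C7 finish.
4. Stereochemistry: C1′, C3a′, C8a′ from (S)-linalool (1,3-transfer in the Ireland–Claisen step, then anti epoxidation and anti opening); C6′ from the tartrate crotylboronate; E alkene from steric control in the allylic transposition; C6 from the (R)-oxazolidinone; C5a from C6 in the photocycloaddition; C9a by axial hydride delivery; C3 by CBS reduction; C7 by equatorial attack of MeLi.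

Key step: step 22

**Remarks**
- Assumption: (S)-(+)-linalool of high enantiomeric purity is taken as a commercial material.
- Locants: rings A/B (cyclohexane/oxepane) carry 1-benzoxepine numbering (O1, C2, C3, C4, C5, C5a, C6, C7, C8, C9, C9a). Rings C/D (cycloheptane/cyclopentane) carry primed azulene numbering (C1′ to C8a′). The bridge is Cα (=CH on C5′) and Cβ (CH2 on C6).
- Q = (2E)-2-[(1R,3aR,6R,8aR)-1,4,4,6-tetramethyl-1-(triethylsilyloxy)octahydroazulen-5(1H)-ylidene]ethyl (cis-fused; bromide 18 without Br). Q′ = the same group with a free 1′-hydroxyl.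

**Route**

Step 1
Reactants: 1 (S)-linalool
Product: 2 (1S)-1-methylcyclopent-2-en-1-ol
Conditions: second-generation Grubbs catalyst (0.5 mol%), CH2Cl2, 40 °C, short reaction time; carried on as a solution
Reagents that add atoms: none
Why: Ring-closing metathesis of the 1,6-diene expels 2-methylpropene and leaves the tertiary carbinol stereocentre of linalool untouched; it is stopped before dehydration of the allylic alcohol sets in.

Step 2
Reactants: 2 (1S)-1-methylcyclopent-2-en-1-ol; 3 2-methylpropanoyl chloride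
Product: 4 (1S)-1-methylcyclopent-2-en-1-yl 2-methylpropanoate
Conditions: n-BuLi, THF, −78 °C; then 3, −78 → 0 °C
Reagents that add atoms: none
Why: O-Acylation of the lithium alkoxide esterifies the tertiary allylic alcohol without the acid that would ionise it, and no stereocentre is touched.

Step 3
Reactants: 4 (1S)-1-methylcyclopent-2-en-1-yl 2-methylpropanoate
Product: 7 2-methyl-2-[(1R)-3-methylcyclopent-2-en-1-yl]propanoic acid, via silyl ketene acetal 5 (not isolated), via trimethylsilyl ester 6 (not isolated)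
Conditions: LiN(i-Pr)2, Me3SiCl, THF, −78 → 55 °C; then 1 M HCl
Reagents that add atoms: none
Why: Ireland–Claisen rearrangement of the tetrasubstituted silyl ketene acetal (no E/Z issue) is suprafacial across the cyclopentene, so the C3a′–C4′ bond and the quaternary C4′ form on the face that carried the ester oxygen and C3a′ is set by 1,3-chirality transfer.

Step 4
Reactants: 7 2-methyl-2-[(1R)-3-methylcyclopent-2-en-1-yl]propanoic acid
Product: 8 methyl 2-methyl-2-[(1R)-3-methylcyclopent-2-en-1-yl]propanoate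
Conditions: MeI, K2CO3, DMF, 20 °C
Reagents that add atoms: iodomethane, CI
Why: SN2 O-methylation of the carboxylate gives the ester, which cannot lactonise onto the epoxide made next.

Step 5
Reactants: 8 methyl 2-methyl-2-[(1R)-3-methylcyclopent-2-en-1-yl]propanoate
Product: 9 methyl 2-methyl-2-[(1S,2S,5R)-5-methyl-6-oxabicyclo[3.1.0]hexan-2-yl]propanoate
Conditions: mCPBA, NaHCO3, CH2Cl2, 0 °C
Reagents that add atoms: 3-chloroperbenzoic acid, OOC(=O)c1cccc(Cl)c1
Why: Prilezhaev epoxidation of the trisubstituted alkene should occur anti to the bulky allylic CMe2CO2Me group, which puts the oxygen that becomes the C1′ hydroxyl trans to C4′.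

Step 6
Reactants: 9 methyl 2-methyl-2-[(1S,2S,5R)-5-methyl-6-oxabicyclo[3.1.0]hexan-2-yl]propanoate
Product: 10 methyl 2-[(1R,2R,3R)-2-ethenyl-3-hydroxy-3-methylcyclopentyl]-2-methylpropanoate
Conditions: CH2=CHMgBr (3 equiv), CuI (20 mol%), THF, −30 → 0 °C; aq. NH4Cl
Reagents that add atoms: vinylmagnesium bromide, C=C[Mg]Br
Why: Copper-catalysed SN2 opening of the trisubstituted epoxide at its secondary carbon (C8a′) with inversion should place the vinyl group cis to C4′ and leave the tertiary C1′ alcohol trans to both (net anti addition across the former alkene).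

Step 7
Reactants: 10 methyl 2-[(1R,2R,3R)-2-ethenyl-3-hydroxy-3-methylcyclopentyl]-2-methylpropanoate
Product: 11 methyl 2-[(1R,2R,3R)-2-ethenyl-3-methyl-3-(triethylsilyloxy)cyclopentyl]-2-methylpropanoate
Conditions: Et3SiOTf, 2,6-lutidine, CH2Cl2, −78 → 0 °C
Reagents that add atoms: triethylsilyl trifluoromethanesulfonate, CC[Si](CC)(CC)OS(=O)(=O)C(F)(F)F
Why: Silyl triflate silylation protects the hindered tertiary alcohol so that it survives the later allylic bromination and Lewis acid steps.

Step 8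
Reactants: 11 methyl 2-[(1R,2R,3R)-2-ethenyl-3-methyl-3-(triethylsilyloxy)cyclopentyl]-2-methylpropanoate
Product: 12 2-[(1R,2R,3R)-2-ethenyl-3-methyl-3-(triethylsilyloxy)cyclopentyl]-2-methylpropanal
Conditions: i-Bu2AlH (1.1 equiv), toluene, −78 °C; aq. potassium sodium tartrate
Reagents that add atoms: none
Why: Partial reduction of the neopentyl-type methyl ester should stop at the aldehyde because the hindered aluminium hemiacetal does not collapse at −78 °C.

Step 9
Reactants: 12 2-[(1R,2R,3R)-2-ethenyl-3-methyl-3-(triethylsilyloxy)cyclopentyl]-2-methylpropanal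
Product: 13 (3S,4R)-2-[(1R,2R,3R)-2-ethenyl-3-methyl-3-(triethylsilyloxy)cyclopentyl]-2,4-dimethylhex-5-en-3-ol
Conditions: tartrate (Z)-crotylboronate (1.5 equiv), 4 Å molecular sieves, toluene, −78 → −20 °C; aq. NaOH
Reagents that add atoms: diisopropyl (4R,5R)-2-[(2Z)-but-2-en-1-yl]-1,3,2-dioxaborolane-4,5-dicarboxylate, C/C=C\CB1O[C@@H](C(=O)OC(C)C)[C@H](C(=O)OC(C)C)O1
Why: Roush crotylboration through a Zimmerman–Traxler chair: the Z reagent gives the syn pair and the (R,R)-tartrate selects the aldehyde face, so C6′ should be R (reagent control); the carbinol centre is removed in step 11.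

Step 10
Reactants: 13 (3S,4R)-2-[(1R,2R,3R)-2-ethenyl-3-methyl-3-(triethylsilyloxy)cyclopentyl]-2,4-dimethylhex-5-en-3-ol
Product: 15 (1R,3aR,5S,6R,8aR)-1,4,4,6-tetramethyl-1-(triethylsilyloxy)decahydroazulen-5-ol, via cycloheptene 14 (not isolated)
Conditions: second-generation Grubbs catalyst (5 mol%), CH2Cl2, 40 °C; then solvent change to EtOAc, Pd/C, H2 (1 atm)
Reagents that add atoms: none
Why: Ring-closing metathesis of the two vinyl groups held cis on ring D closes ring C at C7′–C8′ (helped by the gem-dimethyl group), and hydrogenation of the only alkene completes the cis-fused bicycle without touching a stereocentre.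

Step 11
Reactants: 15 (1R,3aR,5S,6R,8aR)-1,4,4,6-tetramethyl-1-(triethylsilyloxy)decahydroazulen-5-ol
Product: 16 (1R,3aR,6R,8aR)-1,4,4,6-tetramethyl-1-(triethylsilyloxy)octahydroazulen-5(1H)-one
Conditions: Dess–Martin periodinane, NaHCO3, CH2Cl2, 0 → 20 °C
Reagents that add atoms: none
Why: Buffered Dess–Martin oxidation gives the C5′ ketone under neutral conditions that should not epimerise the adjacent C6′ methyl centre.

Step 12
Reactants: 16 (1R,3aR,6R,8aR)-1,4,4,6-tetramethyl-1-(triethylsilyloxy)octahydroazulen-5(1H)-one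
Product: 17 (1R,3aR,5R,6R,8aR)-5-ethenyl-1,4,4,6-tetramethyl-1-(triethylsilyloxy)decahydroazulen-5-ol
Conditions: CH2=CHMgBr, CeCl3, THF, −78 → 0 °C
Reagents that add atoms: vinylmagnesium bromide, C=C[Mg]Br
Why: The weakly basic organocerium reagent should add 1,2 to the hindered, enolisable ketone without enolising it; the new carbinol centre (drawn for attack anti to the C6′ methyl) is lost in the next step.

Step 13
Reactants: 17 (1R,3aR,5R,6R,8aR)-5-ethenyl-1,4,4,6-tetramethyl-1-(triethylsilyloxy)decahydroazulen-5-ol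
Product: 18 (1R,3aR,5E,6R,8aR)-5-(2-bromoethylidene)-1,4,4,6-tetramethyl-1-(triethylsilyloxy)decahydroazulene
Conditions: PBr3 (0.4 equiv), pyridine (0.1 equiv), Et2O, −30 → 0 °C
Reagents that add atoms: phosphorus tribromide, BrP(Br)Br
Why: Bromination of the tertiary vinyl carbinol with allylic transposition (SN2′) gives the primary allylic bromide, and the CH2Br group should settle trans to the quaternary C4′, which is the E alkene.

Step 14
Reactants: 19 (4R)-4-benzyl-1,3-oxazolidin-2-one; 20 3-methylbut-2-enoyl chloride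
Product: 21 (4R)-4-benzyl-3-(3-methylbut-2-enoyl)-1,3-oxazolidin-2-one
Conditions: n-BuLi, THF, −78 °C; then 20, −78 → 0 °C
Reagents that add atoms: none
Why: N-Acylation of the lithiated oxazolidinone installs the senecioyl group on the auxiliary.

Step 15
Reactants: 22 3-hydroxy-3-methylbutan-2-one
Product: 24 2,2,5-trimethylfuran-3(2H)-one, via 5-hydroxy-5-methylhexane-2,4-dione 23 (not isolated)
Conditions: LiN(i-Pr)2 (3.2 equiv), THF, −78 °C; ethyl acetate, −78 → 0 °C; then 2 M HCl, 20 °C
Reagents that add atoms: ethyl acetate, CCOC(C)=O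
Why: Claisen acylation of the methyl ketone enolate (hydroxyl masked as its lithium alkoxide) followed by acid-catalysed cyclodehydration of the α′-hydroxy 1,3-diketone gives the 3(2H)-furanone.

Step 16
Reactants: 21 (4R)-4-benzyl-3-(3-methylbut-2-enoyl)-1,3-oxazolidin-2-one; 18 (1R,3aR,5E,6R,8aR)-5-(2-bromoethylidene)-1,4,4,6-tetramethyl-1-(triethylsilyloxy)decahydroazulene
Product: 25 (4R)-4-benzyl-3-[(2R)-3-methyl-2-Q-but-3-enoyl]-1,3-oxazolidin-2-one
Conditions: NaN(SiMe3)2, THF, −78 °C; then 18, −78 → −40 °C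
Reagents that add atoms: none
Why: Evans alkylation of the sodium dienolate (γ-deprotonation, α-attack with deconjugation to the isopropenyl group): the allylic bromide should approach the chelated Z-enolate anti to the benzyl group, which sets C6 as R and forms the C6–Cβ bond.

Step 17
Reactants: 25 (4R)-4-benzyl-3-[(2R)-3-methyl-2-Q-but-3-enoyl]-1,3-oxazolidin-2-one
Product: 26 (2R)-3-methyl-2-Q-but-3-en-1-ol
Conditions: LiBH4, MeOH (1 equiv), Et2O, 0 °C
Reagents that add atoms: none
Why: Reductive cleavage of the imide releases the auxiliary for recovery and gives the primary alcohol without touching the α-stereocentre.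

Step 18
Reactants: 26 (2R)-3-methyl-2-Q-but-3-en-1-ol
Product: 27 (2R)-3-methyl-2-Q-but-3-enal
Conditions: Dess–Martin periodinane, NaHCO3, CH2Cl2, 0 °C; used crude at once
Reagents that add atoms: none
Why: Neutral Dess–Martin oxidation should keep the α-stereocentre of the β,γ-unsaturated aldehyde from epimerising or moving into conjugation.

Step 19
Reactants: 27 (2R)-3-methyl-2-Q-but-3-enal
Product: 29 (2S)-2-[(1R)-2-methyl-1-Q-prop-2-en-1-yl]oxirane, via lithium chlorohydrin alkoxide 28 (not isolated)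
Conditions: ICH2Cl, n-BuLi (added last, slowly), THF, −78 → 20 °C
Reagents that add atoms: chloroiodomethane, ClCI
Why: Chloromethyllithium made in the presence of the aldehyde adds faster than it enolises, and Felkin–Anh addition (isopropenyl as the large group) should give the chlorohydrin alkoxide that closes to the (S)-epoxide; this C7 centre is temporary (oxidised in step 27) and a minor epimer is removed at 30.

Step 20
Reactants: 29 (2S)-2-[(1R)-2-methyl-1-Q-prop-2-en-1-yl]oxirane; 24 2,2,5-trimethylfuran-3(2H)-one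
Product: 30 5-[(3R,4R)-3-hydroxy-5-methyl-4-Q-hex-5-en-1-yl]-2,2-dimethylfuran-3(2H)-one
Conditions: 24, LiN(i-Pr)2, THF, −78 °C; then BF3·OEt2 and 29, −78 → −40 °C; aq. NH4Cl
Reagents that add atoms: none
Why: γ-Deprotonation of the furanone at its 5-methyl group gives the extended dienolate, which should open the BF3-activated terminal epoxide at CH2 by SN2 attack (enolate alkylation by an epoxide) to form C8–C9; BF3 also keeps the new alkoxide from adding to the furanone.

Step 21
Reactants: 30 5-[(3R,4R)-3-hydroxy-5-methyl-4-Q-hex-5-en-1-yl]-2,2-dimethylfuran-3(2H)-one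
Product: 31 5-[(3R,4R)-3-(tert-butyldimethylsilyloxy)-5-methyl-4-Q-hex-5-en-1-yl]-2,2-dimethylfuran-3(2H)-one
Conditions: t-BuMe2SiCl, imidazole, DMF, 20 °C
Reagents that add atoms: tert-butyldimethylsilyl chloride, CC(C)(C)[Si](C)(C)Cl
Why: Silylation masks the C7 hydroxyl, which would otherwise add to the furanone or trap the oxocarbenium ion of step 23, and keeps C7 apart from the later C3 hydroxyl.

Step 22
Reactants: 31 5-[(3R,4R)-3-(tert-butyldimethylsilyloxy)-5-methyl-4-Q-hex-5-en-1-yl]-2,2-dimethylfuran-3(2H)-one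
Product: 32 (4S,5aR,6R,7R,9aS)-7-(tert-butyldimethylsilyloxy)-2,2,5a-trimethyl-6-Q-octahydro-4,9a-cyclo-1-benzoxepin-3(2H)-one
Conditions: hν (350 nm, Pyrex), degassed MeCN (5 mM), −20 °C
Reagents that add atoms: none
Why: Excitation of the furanone and intersystem crossing give the triplet vinylogous ester, whose β-carbon C9a bonds to the internal alkene carbon C5a through a chair-like six-membered transition state, and the 1,4-biradical closes the C4–C5 bond after spin inversion. The closest known reaction type is the intramolecular enone–alkene [2+2] photocycloaddition of vinylogous esters and 3(2H)-furanones (the first stage of a de Mayo sequence). Ring A closes in the straight 1,6 (6-exo) mode set by the four-atom tether C9–C8–C7–C6, and the cyclobutane (C4, C5, C5a, C9a) then closes as a four-membered ring cis-fused to ring A and to the oxolanone. C5a is controlled by C6: with the Cβ side chain and the C7 silyloxy group equatorial, the alkene is expected to turn its CH2 end, not its methyl group, over the furanone ring and away from the C2 methyl that faces it, so the C5a methyl becomes axial and cis to the side chain; C9a and C4 follow from the cis fusion and are re-set or lost in step 23. The step needs regioselectivity (straight, not crossed, secured by the tether length), facial selectivity (secured by C6) and chemoselectivity (the trisubstituted Cα alkene cannot reach the enone and does not absorb at 350 nm).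

Step 23
Reactants: 32 (4S,5aR,6R,7R,9aS)-7-(tert-butyldimethylsilyloxy)-2,2,5a-trimethyl-6-Q-octahydro-4,9a-cyclo-1-benzoxepin-3(2H)-one
Product: 35 (5aR,6R,7R,9aR)-7-(tert-butyldimethylsilyloxy)-2,2,5a-trimethyl-6-Q-octahydro-1-benzoxepin-3(2H)-one, via oxocarbenium triflate 33 (not isolated), via trimethylsilyl enol ether 34 (not isolated)
Conditions: Me3SiOTf (1.5 equiv), Et3SiH (10 equiv), CH2Cl2, −78 → −40 °C; aq. NaHCO3, then aq. citric acid
Reagents that add atoms: none
Why: Proposed new method: silylation of the C3 ketone by Me3SiOTf makes it a strong acceptor, the ring oxygen on C9a donates, and the strained C4–C9a bond of this donor–acceptor cyclobutane should break heterolytically to the C9a oxocarbenium ion and the C3 silyl enol ether, after which Et3SiH delivers hydride axially to C9a, anti to the axial C5a methyl, to give the trans-fused oxepane (C9a R); the closest known reaction types are the retro-Mannich fragmentation of vinylogous amide photoadducts, the Lewis acid ring opening of alkoxy-substituted donor–acceptor cyclobutanes, the retro-aldol stage of the de Mayo reaction and the Et3SiH/Me3SiOTf reduction of cyclic oxocarbenium ions in reductive etherification.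

Step 24
Reactants: 35 (5aR,6R,7R,9aR)-7-(tert-butyldimethylsilyloxy)-2,2,5a-trimethyl-6-Q-octahydro-1-benzoxepin-3(2H)-one
Product: 36 (3R,5aR,6R,7R,9aR)-7-(tert-butyldimethylsilyloxy)-2,2,5a-trimethyl-6-Q-decahydro-1-benzoxepin-3-ol
Conditions: (S)-2-methyl-CBS-oxazaborolidine (1 equiv), catecholborane, toluene, −78 → −40 °C
Reagents that add atoms: none
Why: CBS reduction under catalyst control: the quaternary C2 acts as the large group and C4H2 as the small one, so the (S)-catalyst should give the (3R)-alcohol, and catecholborane at low temperature leaves the alkene alone.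

Step 25
Reactants: 36 (3R,5aR,6R,7R,9aR)-7-(tert-butyldimethylsilyloxy)-2,2,5a-trimethyl-6-Q-decahydro-1-benzoxepin-3-ol
Product: 37 (3R,5aR,6R,7R,9aR)-7-(tert-butyldimethylsilyloxy)-2,2,5a-trimethyl-6-Q-decahydro-1-benzoxepin-3-yl acetate
Conditions: Ac2O, DMAP, pyridine, 20 → 40 °C
Reagents that add atoms: acetic anhydride, CC(=O)OC(C)=O
Why: DMAP-catalysed acetylation protects the C3 hydroxyl so that only the C7 oxygen is oxidised later.

Step 26
Reactants: 37 (3R,5aR,6R,7R,9aR)-7-(tert-butyldimethylsilyloxy)-2,2,5a-trimethyl-6-Q-decahydro-1-benzoxepin-3-yl acetate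
Product: 38 (3R,5aR,6R,7R,9aR)-7-hydroxy-2,2,5a-trimethyl-6-Q′-decahydro-1-benzoxepin-3-yl acetate
Conditions: HF·pyridine, pyridine/THF, 0 → 20 °C
Reagents that add atoms: none
Why: Buffered fluoride cleaves both silyl ethers (C7–O and C1′–O) while the acetate and the tertiary alcohol survive.

Step 27
Reactants: 38 (3R,5aR,6R,7R,9aR)-7-hydroxy-2,2,5a-trimethyl-6-Q′-decahydro-1-benzoxepin-3-yl acetate
Product: 39 (3R,5aR,6R,9aR)-2,2,5a-trimethyl-7-oxo-6-Q′-decahydro-1-benzoxepin-3-yl acetate
Conditions: Dess–Martin periodinane, NaHCO3, CH2Cl2, 20 °C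
Reagents that add atoms: none
Why: Dess–Martin oxidation of the only secondary alcohol gives the ring A ketone; the tertiary C1′ alcohol is inert and C6, now α to the ketone, already has the equatorial, thermodynamically preferred configuration.

Step 28
Reactants: 39 (3R,5aR,6R,9aR)-2,2,5a-trimethyl-7-oxo-6-Q′-decahydro-1-benzoxepin-3-yl acetate
Product: 41 (3R,5aR,6R,7S,9aR)-6-[(2E)-2-[(1R,3aR,6R,8aR)-1-hydroxy-1,4,4,6-tetramethyloctahydroazulen-5(1H)-ylidene]ethyl]-2,2,5a,7-tetramethyldecahydro-1-benzoxepine-3,7-diol, via target 3-acetate 40 (not isolated)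
Conditions: MeLi (10 equiv), CeCl3, THF, −78 → 0 °C; aq. NH4Cl
Reagents that add atoms: methyllithium, [Li]C
Why: 1,2-Addition of the methylcerium reagent to the chair cyclohexanone should occur from the equatorial direction because the axial path is blocked by the 1,3-related axial C5a methyl, giving the axial C7 hydroxyl (7S) cis to that methyl, and the excess MeLi then cleaves the C3 acetate on warming.

**Compound list**

1 | (S)-linalool [(3S)-3,7-dimethylocta-1,6-dien-3-ol] | C=C[C@@](C)(O)CCC=C(C)C | starting material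
2 | (1S)-1-methylcyclopent-2-en-1-ol | O[C@]1(C)C=CCC1 | intermediate
3 | 2-methylpropanoyl chloride | CC(C)C(Cl)=O | starting material
4 | (1S)-1-methylcyclopent-2-en-1-yl 2-methylpropanoate | CC(C)C(=O)O[C@]1(C)C=CCC1 | intermediate
5 | trimethyl({2-methyl-1-[(1S)-1-methylcyclopent-2-en-1-yl]oxyprop-1-en-1-yl}oxy)silane (silyl ketene acetal) | CC(C)=C(O[Si](C)(C)C)O[C@]1(C)C=CCC1 | intermediate
6 | trimethylsilyl 2-methyl-2-[(1R)-3-methylcyclopent-2-en-1-yl]propanoate | C1=C(C)CC[C@H]1C(C)(C)C(=O)O[Si](C)(C)C | intermediate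
7 | 2-methyl-2-[(1R)-3-methylcyclopent-2-en-1-yl]propanoic acid | C1=C(C)CC[C@H]1C(C)(C)C(O)=O | intermediate
8 | methyl 2-methyl-2-[(1R)-3-methylcyclopent-2-en-1-yl]propanoate | C1=C(C)CC[C@H]1C(C)(C)C(=O)OC | intermediate
9 | methyl 2-methyl-2-[(1S,2S,5R)-5-methyl-6-oxabicyclo[3.1.0]hexan-2-yl]propanoate (epoxide trans to the side chain) | O1[C@H]2[C@@H](CC[C@@]12C)C(C)(C)C(=O)OC | intermediate
10 | methyl 2-[(1R,2R,3R)-2-ethenyl-3-hydroxy-3-methylcyclopentyl]-2-methylpropanoate | C=C[C@@H]1[C@@H](CC[C@@]1(C)O)C(C)(C)C(=O)OC | intermediate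
11 | methyl 2-[(1R,2R,3R)-2-ethenyl-3-methyl-3-(triethylsilyloxy)cyclopentyl]-2-methylpropanoate | C=C[C@@H]1[C@@H](CC[C@@]1(C)O[Si](CC)(CC)CC)C(C)(C)C(=O)OC | intermediate
12 | 2-[(1R,2R,3R)-2-ethenyl-3-methyl-3-(triethylsilyloxy)cyclopentyl]-2-methylpropanal | C=C[C@@H]1[C@@H](CC[C@@]1(C)O[Si](CC)(CC)CC)C(C)(C)C=O | intermediate
13 | (3S,4R)-2-[(1R,2R,3R)-2-ethenyl-3-methyl-3-(triethylsilyloxy)cyclopentyl]-2,4-dimethylhex-5-en-3-ol | C=C[C@@H]1[C@@H](CC[C@@]1(C)O[Si](CC)(CC)CC)C(C)(C)[C@@H](O)[C@H](C)C=C | intermediate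
14 | (1R,3aR,5S,6R,8aR)-1,4,4,6-tetramethyl-1-(triethylsilyloxy)-1,2,3,3a,4,5,6,8a-octahydroazulen-5-ol (C7′=C8′ cycloheptene) | C[C@@H]1C=C[C@@H]2[C@@H](CC[C@@]2(C)O[Si](CC)(CC)CC)C(C)(C)[C@H]1O | intermediate
15 | (1R,3aR,5S,6R,8aR)-1,4,4,6-tetramethyl-1-(triethylsilyloxy)decahydroazulen-5-ol | C[C@@H]1CC[C@@H]2[C@@H](CC[C@@]2(C)O[Si](CC)(CC)CC)C(C)(C)[C@H]1O | intermediate
16 | (1R,3aR,6R,8aR)-1,4,4,6-tetramethyl-1-(triethylsilyloxy)octahydroazulen-5(1H)-one | C[C@@H]1CC[C@@H]2[C@@H](CC[C@@]2(C)O[Si](CC)(CC)CC)C(C)(C)C1=O | intermediate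
17 | (1R,3aR,5R,6R,8aR)-5-ethenyl-1,4,4,6-tetramethyl-1-(triethylsilyloxy)decahydroazulen-5-ol | C[C@@H]1CC[C@@H]2[C@@H](CC[C@@]2(C)O[Si](CC)(CC)CC)C(C)(C)[C@@]1(O)C=C | intermediate
18 | (1R,3aR,5E,6R,8aR)-5-(2-bromoethylidene)-1,4,4,6-tetramethyl-1-(triethylsilyloxy)decahydroazulene (Q–Br) | C[C@@H]1CC[C@@H]2[C@@H](CC[C@@]2(C)O[Si](CC)(CC)CC)C(C)(C)/C1=C/CBr | intermediate
19 | (4R)-4-benzyl-1,3-oxazolidin-2-one | O=C1N[C@H](Cc2ccccc2)CO1 | starting material
20 | 3-methylbut-2-enoyl chloride | CC(C)=CC(Cl)=O | starting material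
21 | (4R)-4-benzyl-3-(3-methylbut-2-enoyl)-1,3-oxazolidin-2-one | CC(C)=CC(=O)N1[C@H](Cc2ccccc2)COC1=O | intermediate
22 | 3-hydroxy-3-methylbutan-2-one | CC(=O)C(C)(C)O | starting material
23 | 5-hydroxy-5-methylhexane-2,4-dione | CC(=O)CC(=O)C(C)(C)O | intermediate
24 | 2,2,5-trimethylfuran-3(2H)-one | CC1=CC(=O)C(C)(C)O1 | intermediate
25 | (4R)-4-benzyl-3-[(2R)-3-methyl-2-Q-but-3-enoyl]-1,3-oxazolidin-2-one | C[C@@H]1CC[C@@H]2[C@@H](CC[C@@]2(C)O[Si](CC)(CC)CC)C(C)(C)/C1=C/C[C@H](C(C)=C)C(=O)N1[C@H](Cc2ccccc2)COC1=O | intermediate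
26 | (2R)-3-methyl-2-Q-but-3-en-1-ol | C[C@@H]1CC[C@@H]2[C@@H](CC[C@@]2(C)O[Si](CC)(CC)CC)C(C)(C)/C1=C/C[C@H](C(C)=C)CO | intermediate
27 | (2R)-3-methyl-2-Q-but-3-enal | C[C@@H]1CC[C@@H]2[C@@H](CC[C@@]2(C)O[Si](CC)(CC)CC)C(C)(C)/C1=C/C[C@H](C(C)=C)C=O | intermediate
28 | lithium (2S,3R)-1-chloro-4-methyl-3-Q-pent-4-en-2-olate | C[C@@H]1CC[C@@H]2[C@@H](CC[C@@]2(C)O[Si](CC)(CC)CC)C(C)(C)/C1=C/C[C@H](C(C)=C)[C@H]([O-])CCl.[Li+] | intermediate
29 | (2S)-2-[(1R)-2-methyl-1-Q-prop-2-en-1-yl]oxirane | C[C@@H]1CC[C@@H]2[C@@H](CC[C@@]2(C)O[Si](CC)(CC)CC)C(C)(C)/C1=C/C[C@H](C(C)=C)[C@H]1CO1 | intermediate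
30 | 5-[(3R,4R)-3-hydroxy-5-methyl-4-Q-hex-5-en-1-yl]-2,2-dimethylfuran-3(2H)-one | C[C@@H]1CC[C@@H]2[C@@H](CC[C@@]2(C)O[Si](CC)(CC)CC)C(C)(C)/C1=C/C[C@H](C(C)=C)[C@H](O)CCC1=CC(=O)C(C)(C)O1 | intermediate
31 | 5-[(3R,4R)-3-(tert-butyldimethylsilyloxy)-5-methyl-4-Q-hex-5-en-1-yl]-2,2-dimethylfuran-3(2H)-one | C[C@@H]1CC[C@@H]2[C@@H](CC[C@@]2(C)O[Si](CC)(CC)CC)C(C)(C)/C1=C/C[C@H](C(C)=C)[C@H](O[Si](C)(C)C(C)(C)C)CCC1=CC(=O)C(C)(C)O1 | intermediate
32 | (4S,5aR,6R,7R,9aS)-7-(tert-butyldimethylsilyloxy)-2,2,5a-trimethyl-6-Q-octahydro-4,9a-cyclo-1-benzoxepin-3(2H)-one (cyclobutane C4–C5–C5a–C9a, cis-fused to ring A and to the oxolanone) | C[C@@H]1CC[C@@H]2[C@@H](CC[C@@]2(C)O[Si](CC)(CC)CC)C(C)(C)/C1=C/C[C@@H]1[C@@]2(C)C[C@@H]3C(=O)C(C)(C)O[C@]23CC[C@H]1O[Si](C)(C)C(C)(C)C | intermediate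
33 | (5aR,6R,7R)-7-(tert-butyldimethylsilyloxy)-2,2,5a-trimethyl-6-Q-3-(trimethylsilyloxy)-2,5,5a,6,7,8,9-heptahydro-1-benzoxepin-1-ium triflate (C9a=O1 oxocarbenium, C3=C4 silyl enol ether) | C[C@@H]1CC[C@@H]2[C@@H](CC[C@@]2(C)O[Si](CC)(CC)CC)C(C)(C)/C1=C/C[C@@H]1[C@@]2(C)CC=C(O[Si](C)(C)C)C(C)(C)[O+]=C2CC[C@H]1O[Si](C)(C)C(C)(C)C.[O-]S(=O)(=O)C(F)(F)F | intermediate
34 | (5aR,6R,7R,9aR)-7-(tert-butyldimethylsilyloxy)-2,2,5a-trimethyl-6-Q-3-(trimethylsilyloxy)-2,5,5a,6,7,8,9,9a-octahydro-1-benzoxepine | C[C@@H]1CC[C@@H]2[C@@H](CC[C@@]2(C)O[Si](CC)(CC)CC)C(C)(C)/C1=C/C[C@@H]1[C@@]2(C)CC=C(O[Si](C)(C)C)C(C)(C)O[C@@H]2CC[C@H]1O[Si](C)(C)C(C)(C)C | intermediate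
35 | (5aR,6R,7R,9aR)-7-(tert-butyldimethylsilyloxy)-2,2,5a-trimethyl-6-Q-octahydro-1-benzoxepin-3(2H)-one (trans-fused) | C[C@@H]1CC[C@@H]2[C@@H](CC[C@@]2(C)O[Si](CC)(CC)CC)C(C)(C)/C1=C/C[C@@H]1[C@@]2(C)CCC(=O)C(C)(C)O[C@@H]2CC[C@H]1O[Si](C)(C)C(C)(C)C | intermediate
36 | (3R,5aR,6R,7R,9aR)-7-(tert-butyldimethylsilyloxy)-2,2,5a-trimethyl-6-Q-decahydro-1-benzoxepin-3-ol | C[C@@H]1CC[C@@H]2[C@@H](CC[C@@]2(C)O[Si](CC)(CC)CC)C(C)(C)/C1=C/C[C@@H]1[C@@]2(C)CC[C@@H](O)C(C)(C)O[C@@H]2CC[C@H]1O[Si](C)(C)C(C)(C)C | intermediate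
37 | (3R,5aR,6R,7R,9aR)-7-(tert-butyldimethylsilyloxy)-2,2,5a-trimethyl-6-Q-decahydro-1-benzoxepin-3-yl acetate | C[C@@H]1CC[C@@H]2[C@@H](CC[C@@]2(C)O[Si](CC)(CC)CC)C(C)(C)/C1=C/C[C@@H]1[C@@]2(C)CC[C@@H](OC(C)=O)C(C)(C)O[C@@H]2CC[C@H]1O[Si](C)(C)C(C)(C)C | intermediate
38 | (3R,5aR,6R,7R,9aR)-7-hydroxy-2,2,5a-trimethyl-6-Q′-decahydro-1-benzoxepin-3-yl acetate | C[C@@H]1CC[C@@H]2[C@@H](CC[C@@]2(C)O)C(C)(C)/C1=C/C[C@@H]1[C@@]2(C)CC[C@@H](OC(C)=O)C(C)(C)O[C@@H]2CC[C@H]1O | intermediate
39 | (3R,5aR,6R,9aR)-2,2,5a-trimethyl-7-oxo-6-Q′-decahydro-1-benzoxepin-3-yl acetate | C[C@@H]1CC[C@@H]2[C@@H](CC[C@@]2(C)O)C(C)(C)/C1=C/C[C@@H]1[C@@]2(C)CC[C@@H](OC(C)=O)C(C)(C)O[C@@H]2CCC1=O | intermediate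
40 | (3R,5aR,6R,7S,9aR)-7-hydroxy-2,2,5a,7-tetramethyl-6-Q′-decahydro-1-benzoxepin-3-yl acetate | C[C@@H]1CC[C@@H]2[C@@H](CC[C@@]2(C)O)C(C)(C)/C1=C/C[C@@H]1[C@@]2(C)CC[C@@H](OC(C)=O)C(C)(C)O[C@@H]2CC[C@]1(C)O | intermediate
41 | (3R,5aR,6R,7S,9aR)-6-[(2E)-2-[(1R,3aR,6R,8aR)-1-hydroxy-1,4,4,6-tetramethyloctahydroazulen-5(1H)-ylidene]ethyl]-2,2,5a,7-tetramethyldecahydro-1-benzoxepine-3,7-diol | C[C@@H]1CC[C@@H]2[C@@H](CC[C@@]2(C)O)C(C)(C)/C1=C/C[C@@H]1[C@@]2(C)CC[C@@H](O)C(C)(C)O[C@@H]2CC[C@]1(C)O | target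

**Step count and risks**

Total step count: 28. Longest linear sequence: 26 (steps 1–13 and 16–28).

The three steps most likely to fail:

Step 23 (proposed new method). What may go wrong: after heterolysis the oxocarbenium ion may lose a proton from C9 or re-close faster than it is reduced; hydride may arrive from the equatorial side and give the cis-fused ether; the tertiary silyl ether may ionise. The fallback uses known chemistry and changes the bond-breaking mode from ionic to radical-anionic; it sets out from 32 and comes back at 35. Treatment of 32 with SmI2 (THF, t-BuOH, −78 → 0 °C) should form the C3 ketyl, a reductive fragmentation known for cyclobutyl ketones from [2+2] photoadducts. β-Scission should break the C4–C9a bond because only this cleavage gives a tertiary α-alkoxy radical. A second electron transfer, protonation at C9a and tautomerisation of the samarium enolate on work-up would give 35. The C9a configuration then depends on protonation from the face opposite the axial C5a methyl and would have to be checked. This detour makes no new compound (F0).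

Step 22 (key step). What may go wrong: poor facial selectivity at the isopropenyl group, whose methyl and CH2 ends differ little in size, so the C5a epimer with the methyl trans to the side chain may compete; crossed addition and reversion of the biradical are further losses. The fallback replaces substrate control by catalyst control; it sets out from 31 and comes back at 32. Compound 31 is irradiated at 366–405 nm in CH2Cl2 at −70 °C in the presence of a chiral oxazaborolidine activated by AlBr3. The Lewis acid binds the furanone carbonyl, shifts its absorption so that only the complex is excited, and shields one face of the C4=C9a bond. Because the cyclobutane is cis-fused to both rings, the furanone face that is attacked fixes C5a; the catalyst enantiomer matched with C6 is used. This detour makes no new compound (F0).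

Step 6. What may go wrong: slow epoxide opening, because the nucleophile must enter next to the cis tert-alkyl group, with magnesium salts promoting rearrangement of the epoxide instead. The fallback uses a linear sp nucleophile; it sets out from 9 and comes back at 10. Lithium (trimethylsilyl)acetylide with BF3·OEt2 (THF, −78 °C) should open 9 at C8a′ with inversion to give the silylalkyne methyl 2-[(1R,2S,3R)-3-hydroxy-3-methyl-2-[(trimethylsilyl)ethynyl]cyclopentyl]-2-methylpropanoate F1. K2CO3 in MeOH then gives the terminal alkyne methyl 2-[(1R,2S,3R)-2-ethynyl-3-hydroxy-3-methylcyclopentyl]-2-methylpropanoate F2. Semihydrogenation (H2, Pd/CaCO3 poisoned with Pb(OAc)2, quinoline) gives 10.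

**Further compounds**

F0 | step 23 | none | none
F0 | step 22 | none | none
F1 | step 6 | methyl 2-[(1R,2S,3R)-3-hydroxy-3-methyl-2-[(trimethylsilyl)ethynyl]cyclopentyl]-2-methylpropanoate | C[Si](C)(C)C#C[C@@H]1[C@@H](CC[C@@]1(C)O)C(C)(C)C(=O)OC
F2 | step 6 | methyl 2-[(1R,2S,3R)-2-ethynyl-3-hydroxy-3-methylcyclopentyl]-2-methylpropanoate | C#C[C@@H]1[C@@H](CC[C@@]1(C)O)C(C)(C)C(=O)OC
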